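**Retrosynthetic overview**

- Numbering: C2 isopropenyl carbon, C3 side-chain carbinol, C4 and C5 methylenes, C6 methylidene-bearing carbon, C7 ring carbinol, then C8, C9, C10 (CH3, Br), C11 (Cl), C12. The route rests on the single cyclohexane ring C7–C12. Oxygenated quaternary C7 and methyl-bearing C10 stand 1,4, and the trans C10–Br/C11–Cl pair is a masked C10=C11 alkene. The ring is therefore the para Diels–Alder adduct of isoprene (C9–C12 plus the methyl) and an acrolein carrying the C7 oxygen (C8, C7, C6).
- Endgame: C6=CH2 comes from Peterson olefination of a C6 ketone. C5–C6 comes from Negishi acylation of an (R)-C3-silyloxy alkylzinc (C3 set by CBS reduction) with the ring acid chloride, so no C6 alkoxide ever sits next to the C7 benzoate.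
- The halogens go in before the side chain, because HBr-type conditions would add to the 1,1-disubstituted alkenes and ionise the tertiary allylic C7 alcohol. The C6 carboxyl group serves as a tether (chlorolactonisation onto C10, Cl to C11). Me3SiBr then exchanges the lactone oxygen for bromide with retention through the chloronium ion.
- Ring order: the carbocycle is the only permanent ring and is closed first, in the enantioselective [4+2] step. The 2-oxabicyclo[2.2.2]octanone bridge is a temporary second ring, closed in step 5 and opened in step 6.

Key step: step 3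

Assumption: the (S)-diamine salt is taken to leave open the dienophile face that leads to the (S)-adduct; this sense of induction with isoprene has to be confirmed on the chlorolactone or a crystalline derivative (anomalous dispersion of the halogen), and the equally available (R)-diamine is used if it proves opposite.

**Route**

Step 1
Reactants: 1 2,2-dimethyl-1,3-dioxan-5-one; 2 benzoyl chloride
Product: 4 2,2-dimethyl-4H-1,3-dioxin-5-yl benzoate, via potassium enolate 3 (not isolated)
Conditions: KN(SiMe3)2 (1.05 equiv), THF, −78 °C; then 2, −78 to 0 °C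
Reagents that add atoms: none
Why: Enolate O-acylation, in which the dissociated potassium enolate of the symmetrical ketone takes up the hard acyl chloride at oxygen to give the enol benzoate, and no stereocentre is formed.

Step 2
Reactants: 4 2,2-dimethyl-4H-1,3-dioxin-5-yl benzoate
Product: 5 2-(benzoyloxy)acrolein (3-oxoprop-1-en-2-yl benzoate)
Conditions: toluene, reflux, trace BHT, acetone distilled off
Reagents that add atoms: none
Why: Thermal retro-hetero-Diels–Alder reaction, since the 4H-1,3-dioxin is the formal [4+2] adduct of the acyloxyacrolein and acetone, and loss of volatile acetone under neutral conditions drives the cycloreversion without exposing the sensitive enal to acid or water.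

Step 3
Reactants: 5 2-(benzoyloxy)acrolein; 6 isoprene
Product: 7 (S)-1-formyl-4-methylcyclohex-3-en-1-yl benzoate
Conditions: (S)-1,1'-binaphthyl-2,2'-diamine (10 mol %), HN(SO2CF3)2 (19 mol %), 6 (5 equiv), EtCN, −60 to −40 °C; aqueous work-up
Reagents that add atoms: none
Why: The primary ammonium salt condenses reversibly with the formyl group of 5 to an alpha-benzoyloxy iminium ion of much lower LUMO energy, isoprene adds to it in a concerted but asynchronous suprafacial [4+2] cycloaddition, and hydrolysis of the product iminium ion releases 7 and the catalyst. The closest known reaction type is the primary-ammonium-catalysed enantioselective Diels–Alder reaction of alpha-acyloxyacroleins with cyclic and simple acyclic dienes. The six-membered carbocycle is closed by intermolecular [4+2] cycloaddition, C8–C9 and C7–C12 being formed in the same step and C10=C11 being left as the new ring alkene. C7 is the only new stereocentre and is set by the catalyst alone: the second ammonium group is expected to hydrogen-bond to the benzoate carbonyl, which fixes the iminium conformation so that one naphthyl ring covers one face of C7=C8 and the diene enters from the other. The step needs para over meta orientation, which the substrates secure because the largest HOMO coefficient of isoprene lies at C9 (the CH2 next to methyl-bearing C10) and the largest LUMO coefficient of the iminium ion lies at unsubstituted C8; endo or exo approach is of no consequence because the diene termini carry no substituents. Low temperature, excess diene and the absence of free base hold back polymerisation of the enal.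

Step 4
Reactants: 7 (S)-1-formyl-4-methylcyclohex-3-en-1-yl benzoate
Product: 8 (S)-1-(benzoyloxy)-4-methylcyclohex-3-ene-1-carboxylic acid
Conditions: NaClO2, NaH2PO4, 2-methyl-2-butene (20 equiv), t-BuOH/H2O, 0 °C to rt
Reagents that add atoms: sodium chlorite, [Na+].[O-]Cl=O
Why: Pinnick oxidation, in which chlorous acid adds to the non-enolisable aldehyde and fragments to the acid while the large excess of 2-methyl-2-butene takes up the hypochlorous acid before it reaches the ring alkene, and C7 is untouched.

Step 5
Reactants: 8 (S)-1-(benzoyloxy)-4-methylcyclohex-3-ene-1-carboxylic acid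
Product: 9 (1S,4S,6S)-6-chloro-1-methyl-3-oxo-2-oxabicyclo[2.2.2]octan-4-yl benzoate
Conditions: NCS (1.1 equiv), MeCN, 0 °C to rt, exclusion of light
Reagents that add atoms: N-chlorosuccinimide, O=C1CCC(=O)N1Cl
Why: Chlorolactonisation (halolactonisation), in which the carboxyl group can reach only the ring face on which C6 stands, so chlorine is delivered to the opposite face in an anti addition, oxygen bonds to the more substituted C10 in the Markovnikov sense (the closure mode known from electrophile-induced cyclisation of alpha-terpineol to the 1,8-cineole skeleton), and C7 thereby fixes C10 (S) and C11 (S) with Cl cis to the benzoate.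

Step 6
Reactants: 9 (1S,4S,6S)-6-chloro-1-methyl-3-oxo-2-oxabicyclo[2.2.2]octan-4-yl benzoate
Product: 11 (1S,3S,4S)-1-(benzoyloxy)-4-bromo-3-chloro-4-methylcyclohexane-1-carboxylic acid, via trimethylsilyl ester 10 (not isolated)
Conditions: Me3SiBr (4 equiv), CH2Cl2, 0 °C to rt; then aqueous pH 4 work-up
Reagents that add atoms: bromotrimethylsilane, C[Si](C)(C)Br
Why: Halosilane cleavage of a tertiary lactone at the alkyl–oxygen bond with neighbouring-group participation, in which silylation of the carbonyl turns the carboxylate into a leaving group, the antiperiplanar C11 chlorine assists ionisation at C10 through a bridged chloronium ion, and bromide opens that ion at the tertiary carbon from the face the oxygen left, so that C10 keeps its configuration by double inversion while release of the boat-shaped bicycle adds driving force.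

Step 7
Reactants: 11 (1S,3S,4S)-1-(benzoyloxy)-4-bromo-3-chloro-4-methylcyclohexane-1-carboxylic acid
Product: 12 (1S,3S,4S)-4-bromo-3-chloro-1-(chlorocarbonyl)-4-methylcyclohexyl benzoate
Conditions: (COCl)2 (1.5 equiv), DMF (2 mol %), CH2Cl2, 0 °C to rt; concentrate, use crude
Reagents that add atoms: oxalyl chloride, O=C(Cl)C(=O)Cl
Why: Acid chloride formation through the chloroiminium (Vilsmeier-type) salt runs under non-basic conditions that leave the tertiary bromide, the secondary chloride and the benzoate alone, and the quaternary alpha-carbon rules out ketene formation.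

Step 8
Reactants: 13 3-chloropropanoyl chloride
Product: 14 3-chloro-N-methoxy-N-methylpropanamide
Conditions: MeNH(OMe)·HCl, pyridine (2.2 equiv), CH2Cl2, 0 °C
Reagents that add atoms: N,O-dimethylhydroxylamine hydrochloride, CNOC.Cl
Why: N-Acylation of the hydroxylamine gives the Weinreb amide, and the weak base pyridine avoids loss of HCl to the acrylamide.

Step 9
Reactants: 14 3-chloro-N-methoxy-N-methylpropanamide; 15 2-bromopropene
Product: 17 1-chloro-4-methylpent-4-en-3-one, via isopropenylmagnesium bromide 16 (not isolated)
Conditions: 15, Mg, THF, 40 °C; then 14, THF, −20 to 0 °C; poured into cold 1 M HCl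
Reagents that add atoms: none
Why: Weinreb ketone synthesis, in which the Grignard reagent adds only once because the magnesium chelate of the tetrahedral adduct survives until the cold acidic quench, which also keeps the liberated amine protonated so that it can neither add to nor dehydrochlorinate the beta-chloro enone.

Step 10
Reactants: 17 1-chloro-4-methylpent-4-en-3-one
Product: 18 (R)-5-chloro-2-methylpent-1-en-3-ol
Conditions: (S)-1-methyl-3,3-diphenyltetrahydro-1H,3H-pyrrolo[1,2-c][1,3,2]oxazaborole (15 mol %), catecholborane (1.5 equiv), toluene, −78 °C; MeOH, then pH 7 buffer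
Reagents that add atoms: none
Why: Corey–Bakshi–Shibata reduction, in which the ketone binds the ring boron of the (S)-oxazaborolidine with the larger isopropenyl group turned away and hydride passes through the six-membered transition state to give the (R)-carbinol C3 (the same sense as acetophenone to (R)-1-phenylethanol), while catecholborane at low temperature does not hydroborate the 1,1-disubstituted alkene.

Step 11
Reactants: 18 (R)-5-chloro-2-methylpent-1-en-3-ol
Product: 19 (R)-tert-butyl[(5-chloro-2-methylpent-1-en-3-yl)oxy]dimethylsilane
Conditions: TBSCl, imidazole, DMF, rt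
Reagents that add atoms: tert-butyldimethylsilyl chloride, CC(C)(C)[Si](C)(C)Cl
Why: Imidazole-promoted O-silylation of the secondary allylic alcohol takes place at oxygen only, so C3 is not touched.

Step 12
Reactants: 19 (R)-tert-butyl[(5-chloro-2-methylpent-1-en-3-yl)oxy]dimethylsilane
Product: 20 (R)-tert-butyl[(5-iodo-2-methylpent-1-en-3-yl)oxy]dimethylsilane
Conditions: NaI (5 equiv), acetone, reflux
Reagents that add atoms: sodium iodide, [Na+].[I-]
Why: Finkelstein reaction, an SN2 halide exchange at the primary carbon C5 driven by precipitation of NaCl, remote from C3.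

Step 13
Reactants: 12 (1S,3S,4S)-4-bromo-3-chloro-1-(chlorocarbonyl)-4-methylcyclohexyl benzoate; 20 (R)-tert-butyl[(5-iodo-2-methylpent-1-en-3-yl)oxy]dimethylsilane
Product: 22 (1S,3S,4S)-4-bromo-1-[(4R)-4-(tert-butyldimethylsilyloxy)-5-methylhex-5-enoyl]-3-chloro-4-methylcyclohexyl benzoate, via alkylzinc iodide 21 (not isolated)
Conditions: 20, Zn dust (activated by BrCH2CH2Br and Me3SiCl), THF, 35 °C; supernatant cannulated off the excess zinc; then 12, Pd(PPh3)4 (5 mol %), THF, 0 °C to rt
Reagents that add atoms: none
Why: Negishi acylation, in which zinc inserts into the primary carbon–iodine bond, zerovalent palladium adds oxidatively to the acyl chloride far faster than to the hindered tertiary bromide, transmetalation and reductive elimination form C5–C6, and the weakly basic alkylzinc leaves benzoate, halides and product ketone alone and forms no alkoxide that could start a benzoate shift.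

Step 14
Reactants: 22 (1S,3S,4S)-4-bromo-1-[(4R)-4-(tert-butyldimethylsilyloxy)-5-methylhex-5-enoyl]-3-chloro-4-methylcyclohexyl benzoate
Product: 23 (1S,3S,4S)-4-bromo-1-[(5R)-5-(tert-butyldimethylsilyloxy)-2-hydroxy-6-methyl-1-(trimethylsilyl)hept-6-en-2-yl]-3-chloro-4-methylcyclohexyl benzoate (C6 epimers)
Conditions: anhydrous CeCl3 (3 equiv), Me3SiCH2Li (3 equiv), THF, −78 °C; then 22, −78 to −40 °C; aq NH4Cl at −40 °C
Reagents that add atoms: (trimethylsilyl)methyllithium, [Li]C[Si](C)(C)C
Why: First half of a Peterson olefination in its organocerium form, in which the small and weakly basic cerium reagent adds to the hindered, enolisable ketone faster than it deprotonates C5 or eliminates HBr, the configuration of the new carbinol C6 is irrelevant because step 16 destroys it, and any shift or loss of the benzoate is harmless because step 15 removes it from either oxygen.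

Step 15
Reactants: 23 (1S,3S,4S)-4-bromo-1-[(5R)-5-(tert-butyldimethylsilyloxy)-2-hydroxy-6-methyl-1-(trimethylsilyl)hept-6-en-2-yl]-3-chloro-4-methylcyclohexyl benzoate
Product: 24 (1S,3S,4S)-4-bromo-1-[(5R)-5-(tert-butyldimethylsilyloxy)-2-hydroxy-6-methyl-1-(trimethylsilyl)hept-6-en-2-yl]-3-chloro-4-methylcyclohexan-1-ol (C6 epimers)
Conditions: i-Bu2AlH (4 equiv), CH2Cl2, −78 °C; aq potassium sodium tartrate
Reagents that add atoms: none
Why: Reductive ester cleavage, in which i-Bu2AlH reduces the benzoate to benzyl alcohol at −78 °C through non-basic aluminium alkoxides that neither eliminate HBr, nor displace a halide, nor trigger a base-type Peterson elimination.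

Step 16
Reactants: 24 (1S,3S,4S)-4-bromo-1-[(5R)-5-(tert-butyldimethylsilyloxy)-2-hydroxy-6-methyl-1-(trimethylsilyl)hept-6-en-2-yl]-3-chloro-4-methylcyclohexan-1-ol
Product: 25 (1S,3S,4S)-4-bromo-3-chloro-1-[(5R)-5-hydroxy-6-methylhepta-1,6-dien-2-yl]-4-methylcyclohexan-1-ol (target)
Conditions: HF·pyridine, THF, 0 °C to rt (polyethylene flask); aq NaHCO3
Reagents that add atoms: none
Why: Acid-type Peterson elimination and fluoride desilylation in one operation, in which protonation of the C6 hydroxyl and beta-silicon-assisted elimination give the C6 methylidene from either C6 epimer, HF cleaves the C3 silyl ether, and the weakly acidic, non-basic medium spares the tertiary bromide and both allylic alcohols.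

**Compound list**

1 | 2,2-dimethyl-1,3-dioxan-5-one | CC1(C)OCC(=O)CO1 | starting material
2 | benzoyl chloride | O=C(Cl)c1ccccc1 | starting material
3 | potassium enolate (potassium 2,2-dimethyl-4H-1,3-dioxin-5-olate) | CC1(C)OCC([O-])=CO1.[K+] | intermediate
4 | 2,2-dimethyl-4H-1,3-dioxin-5-yl benzoate | CC1(C)OCC(OC(=O)c2ccccc2)=CO1 | intermediate
5 | 2-(benzoyloxy)acrolein (3-oxoprop-1-en-2-yl benzoate) | C=C(OC(=O)c1ccccc1)C=O | intermediate
6 | isoprene | C=CC(C)=C | starting material
7 | (S)-1-formyl-4-methylcyclohex-3-en-1-yl benzoate | O=C[C@]1(OC(=O)c2ccccc2)CCC(C)=CC1 | intermediate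
8 | (S)-1-(benzoyloxy)-4-methylcyclohex-3-ene-1-carboxylic acid | OC(=O)[C@]1(OC(=O)c2ccccc2)CCC(C)=CC1 | intermediate
9 | (1S,4S,6S)-6-chloro-1-methyl-3-oxo-2-oxabicyclo[2.2.2]octan-4-yl benzoate | O=C2[C@]1(OC(=O)c3ccccc3)CC[C@](C)(O2)[C@@H](Cl)C1 | intermediate
10 | trimethylsilyl ester (trimethylsilyl (1S,3S,4S)-1-(benzoyloxy)-4-bromo-3-chloro-4-methylcyclohexane-1-carboxylate) | C[Si](C)(C)OC(=O)[C@]1(OC(=O)c2ccccc2)CC[C@](C)(Br)[C@@H](Cl)C1 | intermediate
11 | (1S,3S,4S)-1-(benzoyloxy)-4-bromo-3-chloro-4-methylcyclohexane-1-carboxylic acid | OC(=O)[C@]1(OC(=O)c2ccccc2)CC[C@](C)(Br)[C@@H](Cl)C1 | intermediate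
12 | (1S,3S,4S)-4-bromo-3-chloro-1-(chlorocarbonyl)-4-methylcyclohexyl benzoate | ClC(=O)[C@]1(OC(=O)c2ccccc2)CC[C@](C)(Br)[C@@H](Cl)C1 | intermediate
13 | 3-chloropropanoyl chloride | ClCCC(=O)Cl | starting material
14 | 3-chloro-N-methoxy-N-methylpropanamide | ClCCC(=O)N(C)OC | intermediate
15 | 2-bromopropene | C=C(C)Br | starting material
16 | isopropenylmagnesium bromide | C=C(C)[Mg]Br | intermediate
17 | 1-chloro-4-methylpent-4-en-3-one | C=C(C)C(=O)CCCl | intermediate
18 | (R)-5-chloro-2-methylpent-1-en-3-ol | C=C(C)[C@H](O)CCCl | intermediate
19 | (R)-tert-butyl[(5-chloro-2-methylpent-1-en-3-yl)oxy]dimethylsilane | C=C(C)[C@H](O[Si](C)(C)C(C)(C)C)CCCl | intermediate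
20 | (R)-tert-butyl[(5-iodo-2-methylpent-1-en-3-yl)oxy]dimethylsilane | C=C(C)[C@H](O[Si](C)(C)C(C)(C)C)CCI | intermediate
21 | alkylzinc iodide ([(3R)-3-(tert-butyldimethylsilyloxy)-4-methylpent-4-en-1-yl]zinc iodide) | C=C(C)[C@H](O[Si](C)(C)C(C)(C)C)CC[Zn]I | intermediate
22 | (1S,3S,4S)-4-bromo-1-[(4R)-4-(tert-butyldimethylsilyloxy)-5-methylhex-5-enoyl]-3-chloro-4-methylcyclohexyl benzoate | C=C(C)[C@H](O[Si](C)(C)C(C)(C)C)CCC(=O)[C@]1(OC(=O)c2ccccc2)CC[C@](C)(Br)[C@@H](Cl)C1 | intermediate
23 | (1S,3S,4S)-4-bromo-1-[(5R)-5-(tert-butyldimethylsilyloxy)-2-hydroxy-6-methyl-1-(trimethylsilyl)hept-6-en-2-yl]-3-chloro-4-methylcyclohexyl benzoate, C6 epimers | C=C(C)[C@H](O[Si](C)(C)C(C)(C)C)CCC(O)(C[Si](C)(C)C)[C@]1(OC(=O)c2ccccc2)CC[C@](C)(Br)[C@@H](Cl)C1 | intermediate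
24 | (1S,3S,4S)-4-bromo-1-[(5R)-5-(tert-butyldimethylsilyloxy)-2-hydroxy-6-methyl-1-(trimethylsilyl)hept-6-en-2-yl]-3-chloro-4-methylcyclohexan-1-ol, C6 epimers | C=C(C)[C@H](O[Si](C)(C)C(C)(C)C)CCC(O)(C[Si](C)(C)C)[C@]1(O)CC[C@](C)(Br)[C@@H](Cl)C1 | intermediate
25 | (1S,3S,4S)-4-bromo-3-chloro-1-[(5R)-5-hydroxy-6-methylhepta-1,6-dien-2-yl]-4-methylcyclohexan-1-ol | C=C(C)[C@H](O)CCC(=C)[C@]1(O)CC[C@](C)(Br)[C@@H](Cl)C1 | target

**Step count**

Total steps: 16. Longest linear sequence: 11 (steps 1–7 and 13–16). The side chain (steps 8–12) is made in parallel.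

**Steps most likely to fail**

Step 3.
- What may go wrong: slow turnover with an unactivated acyclic diene, polymerisation of the enal, or insufficient discrimination between the two dienophile faces.
- Fallback: resolution in place of asymmetric catalysis, with the same bonds formed. It sets out from 5 and 6. An achiral Lewis acid (BF3·OEt2, CH2Cl2, −78 °C) or simple heating should give racemic 1-formyl-4-methylcyclohex-3-en-1-yl benzoate F1. Pinnick oxidation as in step 4 then gives racemic 1-(benzoyloxy)-4-methylcyclohex-3-ene-1-carboxylic acid F2. Crystallisation with 1-phenylethylamine, used as whichever enantiomer forms the less soluble salt of the (S)-acid, gives the 1-phenylethylammonium salt of the (S)-acid F3. Acidification comes back to the route at 8.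

Step 5.
- What may go wrong: proton loss from the chloronium ion (allylic chlorination), closure at C11 in the five-membered lactone mode, or unassisted chlorination of the wrong ring face.
- Fallback: intermolecular water capture followed by a separate ring closure. It sets out from 8. Esterification with Me3SiCHN2 gives methyl (S)-1-(benzoyloxy)-4-methylcyclohex-3-ene-1-carboxylate F4. NCS in aqueous acetone then forms the chlorohydrins, with water entering at C10. Only the isomer with the C10 hydroxyl cis to the ester can lactonise, namely methyl (1S,3S,4S)-1-(benzoyloxy)-3-chloro-4-hydroxy-4-methylcyclohexane-1-carboxylate F5. Heating the mixture with catalytic TsOH in toluene, with removal of methanol, converts F5 into 9. The other isomer stays behind as a polar hydroxy ester.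

Step 6.
- What may go wrong: sluggish alkyl–oxygen cleavage of the electron-poor lactone, proton loss from the cation, or leakage through an open cation with loss of configuration at C10.
- Fallback: substitution of a free tertiary alcohol instead of a lactone oxygen, carried out at the aldehyde oxidation level. It sets out from 7. NCS in aqueous acetone gives the chlorohydrin, whose wanted diastereomer is held as the bicyclic lactol (1S,4S,6S)-6-chloro-3-hydroxy-1-methyl-2-oxabicyclo[2.2.2]octan-4-yl benzoate F6 and can be separated from the open-chain isomer. Me3SiBr acts on the hydroxy-aldehyde form, which ionises far more readily with the same chlorine assistance, and gives (1S,3S,4S)-4-bromo-3-chloro-1-formyl-4-methylcyclohexyl benzoate F7. Pinnick oxidation comes back to the route at 11.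

**Further compounds**

F1 | step 3 | racemic 1-formyl-4-methylcyclohex-3-en-1-yl benzoate | O=CC1(OC(=O)c2ccccc2)CCC(C)=CC1
F2 | step 3 | racemic 1-(benzoyloxy)-4-methylcyclohex-3-ene-1-carboxylic acid | OC(=O)C1(OC(=O)c2ccccc2)CCC(C)=CC1
F3 | step 3 | 1-phenylethylammonium (S)-1-(benzoyloxy)-4-methylcyclohex-3-ene-1-carboxylate (hand of the amine not drawn) | CC([NH3+])c1ccccc1.[O-]C(=O)[C@]1(OC(=O)c2ccccc2)CCC(C)=CC1
F4 | step 5 | methyl (S)-1-(benzoyloxy)-4-methylcyclohex-3-ene-1-carboxylate | COC(=O)[C@]1(OC(=O)c2ccccc2)CCC(C)=CC1
F5 | step 5 | methyl (1S,3S,4S)-1-(benzoyloxy)-3-chloro-4-hydroxy-4-methylcyclohexane-1-carboxylate | COC(=O)[C@]1(OC(=O)c2ccccc2)CC[C@](C)(O)[C@@H](Cl)C1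
F6 | step 6 | (1S,4S,6S)-6-chloro-3-hydroxy-1-methyl-2-oxabicyclo[2.2.2]octan-4-yl benzoate | OC2[C@]1(OC(=O)c3ccccc3)CC[C@](C)(O2)[C@@H](Cl)C1
F7 | step 6 | (1S,3S,4S)-4-bromo-3-chloro-1-formyl-4-methylcyclohexyl benzoate | O=C[C@]1(OC(=O)c2ccccc2)CC[C@](C)(Br)[C@@H](Cl)C1
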